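**The long wait.** Time in this flask works twice over 25 min: substrate enters solution slowly, and whatever target forms then sits beside whatever solid remains.

| flask | solid substrate | coupling partner | time |
|---|---|---|---|
| delta | 0.040 M | 1.05 equiv | 25 min |
| theta | 0.060 M | 1.05 equiv | 25 min |
| gamma | 0.10 M | 1.05 equiv | 25 min |
| alpha | 0.15 M | 1.05 equiv | 25 min |
| epsilon | 0.25 M | 1.05 equiv | 25 min |

    solid substrate + target → side product B (k1 = 0.0196 /M/s)
    solid substrate ⇌ dissolved substrate, rate k2*(cs2 - [dissolved substrate]) while solid is left; crystals form when [dissolved substrate] > cs2 (cs2 = 40 mM, k2 = 0.00188 /s)
    dissolved substrate + coupling partner → target (k3 = 0.0711 /M/s)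
    target ⇌ isomer of the product (K4 = 1.36, k4 = 2.62 × 10⁻⁴ /s)
    coupling partner → side product A (k5 = 0.00637 /s)

- [target] at the end for delta, theta, gamma, alpha, epsilon, in this order
- how the row runs (hardly changes / falls all the way / rises, then falls / falls, then rises / rises all the way)

- a species is counted by the solid substrate in it: one side product B counts as two
- given per volume of solution although it is solid: solid substrate
- at the start none of the solid substrate is in solution
- "hardly changes" means that all values lie within two and a half points (for a concentration: within two and a half percent of the largest)
- run time (delta): 25 min

**First instants.** No substrate is in solution at the start, so step 3 waits on step 2. Meanwhile the coupling partner decays with a half-life of 1.8 min by step 5 alone, shorter than the 6.14 min half-life of the gap to solubility. Even at solubility, step 3 takes partner at 0.171 /min against 0.382 /min for step 5, so side product A wins the branch.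

**The middle.** Target therefore forms in the early minutes. This hand reckoning does not work out the height of that rise and stops short of absolute end values. As the partner fades, dissolved substrate climbs towards solubility, and this reckoning takes the solid to be about the surplus, which is the charge minus the solubility.

**The end.** From here target loses ground, and a pace can be reckoned from the surplus. For epsilon the surplus is 0.210 M, and the surplus clock, the half-life of target by step 1 on that solid, is 2.81 min. For alpha it is 5.36 min. Theta's clock of 29.5 min is already shorter than the 44 min forward half-life of step 4, so loss to the solid overtakes isomerisation by theta. Delta's charge equals the solubility, so delta has no surplus and no clock. The reckoning commits to a row that falls, and to target dropping between mid-run and the end by a factor of 21.9 in epsilon and 5.04 in alpha.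

**The forecast.** Unlike this reckoning, the forecast puts figures on the end values: 0.0021 M, 0.0018 M, 0.001 M, 4.500 × 10⁻⁴ M and 1.000 × 10⁻⁴ M, a row that falls all the way. Its ground is this: “Leftover solid above the 40 mM solubility then destroys the target over the remaining time, increasingly so at high loading”.

**The result.** The simulation gives 0.00202 M, 0.00189 M, 0.00127 M, 6.46 × 10⁻⁴ M and 1.60 × 10⁻⁴ M, a row that falls all the way. The shape agrees with the forecast, though epsilon ends higher than forecast.

**Clock against flask.** In epsilon, target goes from 0.824% of the charge at 12.5 min to 0.0638% at the end, a factor of 12.9 against the clock's 21.9. In alpha it goes from 1.93% to 0.431%, a factor of 4.48 against 5.04. Epsilon's low end value comes from the low solubility of dissolved substrate, which also sets how fast it dissolves, acting together with the passing of coupling partner into side product A, and the solubility is the largest single effect. Against the 1.60 × 10⁻⁴ M of the run as it stands, epsilon ends at 0.0250 M without the passing into side product A and at 0.116 M without the low solubility.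

(The numbers were set for the occasion; no experiment stands behind them.)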